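The seven-membered ring is treated as a latent cyclohepta-1,4-diene (azulene numbering: C1 carries the isopropyl group, C3a the methyl group, C6 the CH2O group). C6, vinylic C5 and allylic C4 come from a vinylcarbenoid; C7, C8, ring-fusion C8a and quaternary C3a come from the diene of achiral 3-methyl-2-vinylcyclopent-2-enone. In one operation a chiral dirhodium carbenoid closes a cyclopropane by forming C6–C7, and a Cope rearrangement enlarges it to the seven-membered ring by forming C4–C3a, which sets the quaternary stereocenter. Reductive enol triflation, isopropyl cross-coupling, ester reduction and Mitsunobu esterification with vanillic acid complete the synthesis.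

Key step: step 3

Remark: the facial sense of carbenoid transfer from Rh2(DOSP)4 is assumed to follow the usual model for donor/acceptor carbenoids and monosubstituted alkenes; on that model Rh2(S-DOSP)4 should give (1S,2S)-5 and hence (3aR)-6, and Rh2(R-DOSP)4 would be used if the sense were the reverse.

Step 1
Reactants: 1 2-bromo-3-methylcyclopent-2-en-1-one
Product: 2 2-ethenyl-3-methylcyclopent-2-en-1-one
Conditions: tributyl(vinyl)stannane (1.2 equiv), Pd(PPh3)4 (5 mol%), BHT (cat.), toluene, 100 °C
Reagents that add atoms: tributyl(vinyl)stannane, C=C[Sn](CCCC)(CCCC)CCCC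
Why: Stille cross-coupling of an α-bromoenone with a vinylstannane is a standard sp2–sp2 coupling that leaves the enone intact and creates no stereocenter.

Step 2
Reactants: 3 methyl but-3-enoate
Product: 4 methyl 2-diazobut-3-enoate
Conditions: p-ABSA (1.2 equiv), DBU (1.3 equiv), MeCN, 0 °C; cold filtration through silica, solution used at once
Reagents that add atoms: 4-acetamidobenzenesulfonyl azide (p-ABSA), CC(=O)Nc1ccc(cc1)S(=O)(=O)N=[N+]=[N-]
Why: Regitz deprotonative diazo transfer, in which DBU forms the dienolate of the β,γ-unsaturated ester and its α-carbon attacks the sulfonyl azide; the product is kept cold because it slowly electrocyclises to a pyrazole.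

Step 3
Reactants: 2 2-ethenyl-3-methylcyclopent-2-en-1-one; 4 methyl 2-diazobut-3-enoate
Product: 6 methyl (3aR)-3a-methyl-1-oxo-1,2,3,3a,4,7-hexahydroazulene-6-carboxylate, via cis-divinylcyclopropane 5 (not isolated)
Conditions: Rh2(S-DOSP)4 (1 mol%), 2 (1.5 equiv), slow addition of 4, pentane/PhCF3, −40 °C → rt; then toluene, 100 °C
Reagents that add atoms: none
Why: Rh2(S-DOSP)4 decomposes 4 to a donor/acceptor rhodium vinylcarbenoid whose carbenoid carbon adds in a concerted, asynchronous [2+1] fashion to the terminal CH=CH2 of 2, closing a cyclopropane and forming the C6–C7 bond, and the cis-divinylcyclopropane 5 then undergoes a [3,3] Cope rearrangement through the obligatory boat transition state, which breaks the cyclopropane bond between the two alkenyl-bearing carbons, joins the vinyl CH2 (C4) to the methyl-bearing ring carbon (C3a) and so enlarges the three-membered ring to the seven-membered ring. The closest known reaction type is the tandem cyclopropanation/Cope (formal [4+3]) annulation of vinyldiazoacetates with 1,3-dienes under chiral dirhodium tetracarboxylate catalysis, which is established for dienes with a disubstituted terminus that ends as a quaternary carbon. The only new stereocenter in 6, quaternary C3a, is controlled by the catalyst: the prolinate ligands fix the two cyclopropane stereocenters of 5, and the boat geometry together with the ring-locked geometry of the tetrasubstituted alkene transfers them stereospecifically to C3a. The step needs site selectivity for the monosubstituted vinyl group over the tetrasubstituted enone alkene and the ketone oxygen, secured by the steric and electronic preference of the electrophilic carbenoid for the terminal CH2, and cis selectivity in the cyclopropanation, which is intrinsic to donor/acceptor carbenoids that place the donor vinyl group syn to the alkene substituent. Regiochemistry is fixed by the mechanism, since the carbenoid carbon can only end up bonded to the former terminal CH2 and its vinyl terminus to the far end of the diene. The methyl group that points inward at the reacting diene terminus slows the Cope step, hence the heating, while conjugation of both new alkenes (enoate and enone) provides the driving force.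

Step 4
Reactants: 6 methyl (3aR)-3a-methyl-1-oxo-1,2,3,3a,4,7-hexahydroazulene-6-carboxylate
Product: 8 methyl (3aR)-3a-methyl-1-[(trifluoromethanesulfonyl)oxy]-2,3,3a,4,7,8-hexahydroazulene-6-carboxylate, via lithium enolate 7 (not isolated)
Conditions: LiBH(s-Bu)3 (1.05 equiv), THF, −78 °C; then PhNTf2 (1.2 equiv), −78 → 0 °C; H2O work-up
Reagents that add atoms: N-phenylbis(trifluoromethanesulfonimide) (PhNTf2), FC(F)(F)S(=O)(=O)N(c1ccccc1)S(=O)(=O)C(F)(F)F
Why: Conjugate hydride addition of the bulky borohydride to the s-cis exocyclic enone, which is far more electrophilic than the enoate, should give the tetrasubstituted C1=C8a enolate regiospecifically, and in situ O-triflation (reductive enolate trapping) fixes it as the enol triflate without touching C3a.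

Step 5
Reactants: 8 methyl (3aR)-3a-methyl-1-[(trifluoromethanesulfonyl)oxy]-2,3,3a,4,7,8-hexahydroazulene-6-carboxylate
Product: 9 methyl (3aR)-3a-methyl-1-(propan-2-yl)-2,3,3a,4,7,8-hexahydroazulene-6-carboxylate
Conditions: i-PrZnBr (2 equiv), Pd(OAc)2 (2 mol%), CPhos (4 mol%), THF/toluene, rt
Reagents that add atoms: isopropylzinc bromide, CC(C)[Zn]Br
Why: Negishi cross-coupling of an alkenyl triflate with a secondary alkylzinc halide, where the CPhos-ligated palladium should favour reductive elimination over β-hydride elimination so that isopropyl is transferred without isomerisation, and the ester is inert to the organozinc.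

Step 6
Reactants: 9 methyl (3aR)-3a-methyl-1-(propan-2-yl)-2,3,3a,4,7,8-hexahydroazulene-6-carboxylate
Product: 10 [(3aR)-3a-methyl-1-(propan-2-yl)-2,3,3a,4,7,8-hexahydroazulen-6-yl]methanol
Conditions: i-Bu2AlH (2.5 equiv), CH2Cl2, −78 °C; aq. potassium sodium tartrate
Reagents that add atoms: none
Why: 1,2-Reduction of the α,β-unsaturated ester by the aluminium hydride at low temperature should stop cleanly at the allylic alcohol, with both alkenes inert.

Step 7
Reactants: 10 [(3aR)-3a-methyl-1-(propan-2-yl)-2,3,3a,4,7,8-hexahydroazulen-6-yl]methanol; 11 4-hydroxy-3-methoxybenzoic acid (vanillic acid)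
Product: 12 [(3aR)-3a-methyl-1-(propan-2-yl)-2,3,3a,4,7,8-hexahydroazulen-6-yl]methyl 4-hydroxy-3-methoxybenzoate
Conditions: PPh3 (1.3 equiv), DIAD (1.3 equiv), THF, 0 °C → rt
Reagents that add atoms: none
Why: Mitsunobu esterification, in which the carboxylic acid is far more acidic than the phenol, so the carboxylate should displace the primary allylic oxyphosphonium by SN2 and the phenol needs no protection.

Compound list
1 | 2-bromo-3-methylcyclopent-2-en-1-one | CC1=C(Br)C(=O)CC1 | starting material
2 | 2-ethenyl-3-methylcyclopent-2-en-1-one | CC1=C(C=C)C(=O)CC1 | intermediate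
3 | methyl but-3-enoate | C=CCC(=O)OC | starting material
4 | methyl 2-diazobut-3-enoate | C=CC(=[N+]=[N-])C(=O)OC | intermediate
5 | methyl (1S,2S)-1-ethenyl-2-(2-methyl-5-oxocyclopent-1-en-1-yl)cyclopropane-1-carboxylate | COC(=O)[C@]1(C=C)C[C@H]1C1=C(C)CCC1=O | intermediate
6 | methyl (3aR)-3a-methyl-1-oxo-1,2,3,3a,4,7-hexahydroazulene-6-carboxylate | COC(=O)C1=CC[C@@]2(C)CCC(=O)C2=CC1 | intermediate
7 | lithium (3aR)-6-(methoxycarbonyl)-3a-methyl-2,3,3a,4,7,8-hexahydroazulen-1-olate | [Li+].COC(=O)C1=CC[C@@]2(C)CCC([O-])=C2CC1 | intermediate
8 | methyl (3aR)-3a-methyl-1-[(trifluoromethanesulfonyl)oxy]-2,3,3a,4,7,8-hexahydroazulene-6-carboxylate | COC(=O)C1=CC[C@@]2(C)CCC(OS(=O)(=O)C(F)(F)F)=C2CC1 | intermediate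
9 | methyl (3aR)-3a-methyl-1-(propan-2-yl)-2,3,3a,4,7,8-hexahydroazulene-6-carboxylate | COC(=O)C1=CC[C@@]2(C)CCC(C(C)C)=C2CC1 | intermediate
10 | [(3aR)-3a-methyl-1-(propan-2-yl)-2,3,3a,4,7,8-hexahydroazulen-6-yl]methanol | OCC1=CC[C@@]2(C)CCC(C(C)C)=C2CC1 | intermediate
11 | 4-hydroxy-3-methoxybenzoic acid (vanillic acid) | COc1cc(C(=O)O)ccc1O | starting material
12 | [(3aR)-3a-methyl-1-(propan-2-yl)-2,3,3a,4,7,8-hexahydroazulen-6-yl]methyl 4-hydroxy-3-methoxybenzoate | COc1cc(C(=O)OCC2=CC[C@@]3(C)CCC(C(C)C)=C3CC2)ccc1O | target

Total step count: 7. Longest linear sequence: 6 steps (steps 1, 3, 4, 5, 6 and 7, from compound 1).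

Steps most likely to fail

Step 3. The electrophilic carbenoid may be diverted by the Lewis-basic, electron-poor dienone (attack at the ketone oxygen, sluggish cyclopropanation). The boat Cope closure may also stall against the inward-pointing methyl group or erode enantiomeric purity on prolonged heating. The fallback sets out from 2 and masks the ketone first. Ketalisation with 1,2-bis(trimethylsilyloxy)ethane and catalytic TMSOTf (CH2Cl2, −78 °C) should give the more electron-rich, non-coordinating diene 6-ethenyl-7-methyl-1,4-dioxaspiro[4.4]non-6-ene F1. The carbenoid from 4 under Rh2(S-DOSP)4 should then give the cyclopropane methyl (1S,2S)-1-ethenyl-2-(7-methyl-1,4-dioxaspiro[4.4]non-6-en-6-yl)cyclopropane-1-carboxylate F2. This is isolated and rearranged thermally in a separate operation (xylene, 130 °C) to the ethylene ketal of 6, methyl (3aR)-1,1-(ethane-1,2-diyldioxy)-3a-methyl-1,2,3,3a,4,7-hexahydroazulene-6-carboxylate F3. Mild hydrolysis (PPTS, aqueous acetone) comes back to the route at 6.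

Step 5. β-Hydride elimination and reinsertion at the isopropyl–palladium intermediate (chain walking to the n-propyl isomer, or simple reduction of the triflate) may compete, and transmetalation at the hindered tetrasubstituted alkenylpalladium may be slow. The fallback sets out from 8 and avoids an sp3 organometallic. Suzuki–Miyaura coupling with isopropenylboronic acid pinacol ester (PdCl2(dppf), K3PO4, dioxane/H2O, 80 °C) should give the diene methyl (3aR)-3a-methyl-1-(prop-1-en-2-yl)-2,3,3a,4,7,8-hexahydroazulene-6-carboxylate F4. Site-selective hydrogenation of its 1,1-disubstituted alkene (H2, 1 atm, RhCl(PPh3)3, benzene) comes back to the route at 9.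

Step 4. Competing 1,2-reduction of the ketone, over-reduction of the enoate, or incomplete O-sulfonylation of the hindered, borane-associated enolate may lower the yield. The fallback sets out from 6 and replaces the hydride by a catalytic 1,4-hydrosilylation. RhCl(PPh3)3 (cat.) and Et3SiH (benzene, 50 °C) should give regiospecifically the silyl enol ether methyl (3aR)-3a-methyl-1-[(triethylsilyl)oxy]-2,3,3a,4,7,8-hexahydroazulene-6-carboxylate F5. Fluoride-triggered triflation (CsF, PhNTf2, DME, rt) comes back to the route at 8.

Further compounds
F1 | step 3 | 6-ethenyl-7-methyl-1,4-dioxaspiro[4.4]non-6-ene | C=CC1=C(C)CCC12OCCO2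
F2 | step 3 | methyl (1S,2S)-1-ethenyl-2-(7-methyl-1,4-dioxaspiro[4.4]non-6-en-6-yl)cyclopropane-1-carboxylate | COC(=O)[C@]1(C=C)C[C@H]1C1=C(C)CCC12OCCO2
F3 | step 3 | methyl (3aR)-1,1-(ethane-1,2-diyldioxy)-3a-methyl-1,2,3,3a,4,7-hexahydroazulene-6-carboxylate | COC(=O)C1=CC[C@@]2(C)CCC3(OCCO3)C2=CC1
F4 | step 5 | methyl (3aR)-3a-methyl-1-(prop-1-en-2-yl)-2,3,3a,4,7,8-hexahydroazulene-6-carboxylate | COC(=O)C1=CC[C@@]2(C)CCC(C(C)=C)=C2CC1
F5 | step 4 | methyl (3aR)-3a-methyl-1-[(triethylsilyl)oxy]-2,3,3a,4,7,8-hexahydroazulene-6-carboxylate | COC(=O)C1=CC[C@@]2(C)CCC(O[Si](CC)(CC)CC)=C2CC1
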